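The pyranone ring (ring C) is disconnected at C4–C4a. An intramolecular Friedel–Crafts acylation of a β-aryloxycinnamic acid, activated as a mixed anhydride, forms this bond and closes ring C in one operation. The step exploits the substitution of ring A: C4a lies between O1 and the C5 methoxy group, while C8, the only other carbon ortho to O1, carries hydrogen in the target and can hold a bromine that is removed at the end, so acylation can occur only at C4a. The precursor is the (Z)-3-aryloxy-3-arylacrylic acid assembled from a 2-bromophenol (ring A) and an arylpropiolate (ring B) that carries the side chain derived from the Roche ester.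

Key step: step 12

Remark: positions are given in chromone numbering (O1, C2 to C8a; ring A = benzo ring, ring C = pyranone, ring B = 2-aryl group); compounds 17, 18 and 19 are drawn as the Z isomers expected from anti addition in step 10, and any E isomer would be carried along, because the push–pull alkene equilibrates under the acidic conditions of step 12.

Step 1
Reactants: 1 3-hydroxy-4,5-dimethoxybenzaldehyde
Product: 2 2-bromo-3-hydroxy-4,5-dimethoxybenzaldehyde
Conditions: Br2 (1.05 equiv), NaOAc, Fe powder (cat.), AcOH, rt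
Reagents that add atoms: bromine, BrBr
Why: Electrophilic aromatic bromination which, as with isovanillin under these buffered conditions, should place the bromine at C2, between the hydroxyl and the formyl group, the site ortho to the free hydroxyl and para to the C5 methoxy.

Step 2
Reactants: 2 2-bromo-3-hydroxy-4,5-dimethoxybenzaldehyde
Product: 3 3-(benzyloxy)-2-bromo-4,5-dimethoxybenzaldehyde
Conditions: BnBr, K2CO3, DMF, rt
Reagents that add atoms: benzyl bromide, BrCc1ccccc1
Why: Williamson etherification of the only phenoxide with a benzylic bromide, under conditions to which the aldehyde and the aryl bromide are inert.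

Step 3
Reactants: 3 3-(benzyloxy)-2-bromo-4,5-dimethoxybenzaldehyde
Product: 5 3-(benzyloxy)-2-bromo-4,5-dimethoxyphenol, via aryl formate 4 (not isolated)
Conditions: mCPBA, CH2Cl2, rt; then K2CO3 (cat.), MeOH, rt
Reagents that add atoms: 3-chloroperoxybenzoic acid (mCPBA), OOC(=O)c1cccc(Cl)c1
Why: Baeyer–Villiger (Dakin-type) oxidation in which the electron-rich aryl group with its para methoxy migrates in preference to hydrogen, followed by methanolysis of the aryl formate; benzyl ether and aryl bromide do not react with the peracid.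

Step 4
Reactants: 6 methyl (R)-3-hydroxy-2-methylpropanoate
Product: 7 methyl (R)-3-(benzyloxy)-2-methylpropanoate
Conditions: BnOC(=NH)CCl3, TfOH (cat.), CH2Cl2/cyclohexane, 0 °C → rt
Reagents that add atoms: benzyl 2,2,2-trichloroacetimidate, N=C(OCc1ccccc1)C(Cl)(Cl)Cl
Why: Acid-catalysed O-benzylation with a trichloroacetimidate, which avoids the basic conditions that could epimerise the α-stereocentre or cause β-elimination.

Step 5
Reactants: 7 methyl (R)-3-(benzyloxy)-2-methylpropanoate
Product: 8 (R)-3-(benzyloxy)-2-methylpropanal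
Conditions: i-Bu2AlH (1.1 equiv), CH2Cl2, −78 °C; MeOH quench, aq. KNaC4H4O6 (potassium sodium tartrate); crude aldehyde used at once
Reagents that add atoms: none
Why: Partial hydride reduction of the ester, in which the tetrahedral aluminium hemiacetal persists at −78 °C until the quench; the α-stereocentre is preserved by keeping the aldehyde cold and using it crude.

Step 6
Reactants: 8 (R)-3-(benzyloxy)-2-methylpropanal
Product: 9 (S)-4-(benzyloxy)-3-methylbut-1-ene
Conditions: Ph3PCH3Br, KN(SiMe3)2, THF, 0 °C; then 8, −78 °C → rt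
Reagents that add atoms: methyltriphenylphosphonium bromide, C[P+](c1ccccc1)(c1ccccc1)c1ccccc1.[Br-]
Why: Wittig methylenation with a salt-free non-stabilised ylide, which adds to the aldehyde faster than it enolises it, so the stereocentre keeps its spatial arrangement (the descriptor changes from R to S only through the change in substituent ranking).

Step 7
Reactants: 9 (S)-4-(benzyloxy)-3-methylbut-1-ene; 10 4-bromo-2-iodo-1-methoxybenzene
Product: 12 2-[(3S)-4-(benzyloxy)-3-methylbutyl]-4-bromo-1-methoxybenzene, via B-alkyl-9-BBN 11 (not isolated)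
Conditions: 9-BBN, THF, 0 °C → rt; then 10 (1.0 equiv), PdCl2(dppf) (cat.), aq. K3PO4, DMF, rt
Reagents that add atoms: none
Why: Anti-Markovnikov hydroboration of the terminal alkene followed by B-alkyl Suzuki–Miyaura coupling, in which oxidative addition of zerovalent palladium into the C–I bond is far faster at room temperature than into the C–Br bond, so the bromide is kept and the stereocentre is not involved.

Step 8
Reactants: 12 2-[(3S)-4-(benzyloxy)-3-methylbutyl]-4-bromo-1-methoxybenzene
Product: 14 2-[(3S)-4-(benzyloxy)-3-methylbutyl]-4-iodo-1-methoxybenzene, via aryllithium 13 (not isolated)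
Conditions: n-BuLi (1.05 equiv), THF, −78 °C; then I2, −78 °C → rt
Reagents that add atoms: iodine, II
Why: Bromine–lithium exchange, faster at −78 °C than any deprotonation of the ethers, followed by iodinolysis of the aryllithium, provides the aryl iodide that the propiolate coupling requires.

Step 9
Reactants: 14 2-[(3S)-4-(benzyloxy)-3-methylbutyl]-4-iodo-1-methoxybenzene; 15 methyl propiolate
Product: 16 methyl 3-{3-[(3S)-4-(benzyloxy)-3-methylbutyl]-4-methoxyphenyl}prop-2-ynoate
Conditions: PdCl2(PPh3)2 (cat.), CuI (cat.), K2CO3, THF, 65 °C, 15 added in portions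
Reagents that add atoms: none
Why: Sonogashira coupling of an aryl iodide with an electron-poor alkyne under carbonate conditions, which avoid the amine conjugate addition and oligomerisation that propiolates suffer with amine bases.

Step 10
Reactants: 5 3-(benzyloxy)-2-bromo-4,5-dimethoxyphenol; 16 methyl 3-{3-[(3S)-4-(benzyloxy)-3-methylbutyl]-4-methoxyphenyl}prop-2-ynoate
Product: 17 methyl (Z)-3-[3-(benzyloxy)-2-bromo-4,5-dimethoxyphenoxy]-3-{3-[(3S)-4-(benzyloxy)-3-methylbutyl]-4-methoxyphenyl}prop-2-enoate
Conditions: Cs2CO3 (0.5 equiv), DMF, 70 °C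
Reagents that add atoms: none
Why: Base-mediated oxa-Michael addition of the phenoxide to the β-carbon of the arylpropiolate, the classical route to β-aryloxycinnamates, in which anti addition should favour the Z isomer and the geometry is not critical for step 12.

Step 11
Reactants: 17 methyl (Z)-3-[3-(benzyloxy)-2-bromo-4,5-dimethoxyphenoxy]-3-{3-[(3S)-4-(benzyloxy)-3-methylbutyl]-4-methoxyphenyl}prop-2-enoate
Product: 18 (Z)-3-[3-(benzyloxy)-2-bromo-4,5-dimethoxyphenoxy]-3-{3-[(3S)-4-(benzyloxy)-3-methylbutyl]-4-methoxyphenyl}prop-2-enoic acid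
Conditions: LiOH·H2O, THF/MeOH/H2O, rt; then 1 M HCl to pH 3, 0 °C
Reagents that add atoms: lithium hydroxide, [Li+].[OH-]
Why: Saponification of the methyl ester by acyl substitution, with the β-carbon shielded from hydroxide by its aryl and aryloxy substituents and all ethers stable to base.

Step 12
Reactants: 18 (Z)-3-[3-(benzyloxy)-2-bromo-4,5-dimethoxyphenoxy]-3-{3-[(3S)-4-(benzyloxy)-3-methylbutyl]-4-methoxyphenyl}prop-2-enoic acid
Product: 20 7-(benzyloxy)-2-{3-[(3S)-4-(benzyloxy)-3-methylbutyl]-4-methoxyphenyl}-8-bromo-5,6-dimethoxy-4H-chromen-4-one, via mixed trifluoroacetic anhydride 19 (not isolated)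
Conditions: (CF3CO)2O (3 equiv), CH2Cl2, 0 °C → rt; aq. NaHCO3 work-up
Reagents that add atoms: none
Why: The acid is converted into mixed anhydride 19, which ionises easily because the β-aryloxy and β-anisyl donors stabilise the resulting ketene-like acylium ion; this electrophile attacks the ring A carbon ortho to the ether oxygen, and the σ-complex loses a proton to give the chromone. The closest known reaction type is the acid-mediated Ruhemann-type cyclisation of β-aryloxycinnamic acids to flavones, an intramolecular Friedel–Crafts acylation. Ring C is closed as a six-membered ring by attack of an arene carbon on an acyl carbon whose C=O stays exocyclic (6-exo-trig on the anhydride, 6-exo-dig on the acylium ion). No stereocentre is formed, and the side-chain centre is remote and untouched. The step needs regioselectivity between the two carbons ortho to the ether oxygen, secured by the bromine on the future C8, which leaves only the future C4a (ortho to O1, ortho to methoxy, para to benzyloxy) free; it also needs chemoselectivity against indenone formation on ring B, secured because the ring B carbons within reach are meta to its methoxy group and would close a five-membered ring. Any E isomer should equilibrate with the Z isomer through C-protonation of the push–pull alkene by the liberated CF3CO2H, so both funnel to 20.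

Step 13
Reactants: 20 7-(benzyloxy)-2-{3-[(3S)-4-(benzyloxy)-3-methylbutyl]-4-methoxyphenyl}-8-bromo-5,6-dimethoxy-4H-chromen-4-one
Product: 23 7-(benzyloxy)-2-{3-[(3S)-4-(benzyloxy)-3-methylbutyl]-4-methoxyphenyl}-8-bromo-3-hydroxy-5,6-dimethoxy-4H-chromen-4-one, via 3-lithioflavone 21 (not isolated), via dimethyl 3-boronate 22 (not isolated)
Conditions: LiN(i-Pr)2 (1.5 equiv), THF, −78 °C; B(OMe)3, −78 °C → 0 °C; then AcOH, 30% H2O2, 0 °C → rt
Reagents that add atoms: hydrogen peroxide, OO
Why: C3 lithiation of the flavone by the amide base gives a vinyllithium held by the C4 carbonyl, which is borylated and oxidised to the flavonol (lithiation–boration–oxidation); the amide base does not exchange the C8 bromine, which has no ortho hydrogen for aryne formation.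

Step 14
Reactants: 23 7-(benzyloxy)-2-{3-[(3S)-4-(benzyloxy)-3-methylbutyl]-4-methoxyphenyl}-8-bromo-3-hydroxy-5,6-dimethoxy-4H-chromen-4-one
Product: 24 3,7-dihydroxy-2-{3-[(3S)-4-hydroxy-3-methylbutyl]-4-methoxyphenyl}-5,6-dimethoxy-4H-chromen-4-one (CNP0267774.1)
Conditions: H2 (1 atm), 10% Pd/C, NaOAc, MeOH/EtOAc, rt
Reagents that add atoms: none
Why: Heterogeneous hydrogenolysis over Pd/C cleaves both O-benzyl groups and, with NaOAc taking up HBr, the C8–Br bond (hydrodebromination), while the flavonol core and the remote stereocentre are not affected.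

Compound list
1 | 3-hydroxy-4,5-dimethoxybenzaldehyde | COc1cc(C=O)cc(O)c1OC | starting material
2 | 2-bromo-3-hydroxy-4,5-dimethoxybenzaldehyde | COc1cc(C=O)c(Br)c(O)c1OC | intermediate
3 | 3-(benzyloxy)-2-bromo-4,5-dimethoxybenzaldehyde | COc1cc(C=O)c(Br)c(OCc2ccccc2)c1OC | intermediate
4 | 3-(benzyloxy)-2-bromo-4,5-dimethoxyphenyl formate | COc1cc(OC=O)c(Br)c(OCc2ccccc2)c1OC | intermediate (not isolated)
5 | 3-(benzyloxy)-2-bromo-4,5-dimethoxyphenol | COc1cc(O)c(Br)c(OCc2ccccc2)c1OC | intermediate
6 | methyl (R)-3-hydroxy-2-methylpropanoate | COC(=O)[C@H](C)CO | starting material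
7 | methyl (R)-3-(benzyloxy)-2-methylpropanoate | COC(=O)[C@H](C)COCc1ccccc1 | intermediate
8 | (R)-3-(benzyloxy)-2-methylpropanal | O=C[C@H](C)COCc1ccccc1 | intermediate
9 | (S)-4-(benzyloxy)-3-methylbut-1-ene | C=C[C@H](C)COCc1ccccc1 | intermediate
10 | 4-bromo-2-iodo-1-methoxybenzene | COc1ccc(Br)cc1I | starting material
11 | 9-[(3S)-4-(benzyloxy)-3-methylbutyl]-9-borabicyclo[3.3.1]nonane | B1(CC[C@H](C)COCc2ccccc2)C2CCCC1CCC2 | intermediate (not isolated)
12 | 2-[(3S)-4-(benzyloxy)-3-methylbutyl]-4-bromo-1-methoxybenzene | COc1ccc(Br)cc1CC[C@H](C)COCc1ccccc1 | intermediate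
13 | {3-[(3S)-4-(benzyloxy)-3-methylbutyl]-4-methoxyphenyl}lithium | COc1ccc([Li])cc1CC[C@H](C)COCc1ccccc1 | intermediate (not isolated)
14 | 2-[(3S)-4-(benzyloxy)-3-methylbutyl]-4-iodo-1-methoxybenzene | COc1ccc(I)cc1CC[C@H](C)COCc1ccccc1 | intermediate
15 | methyl propiolate | C#CC(=O)OC | starting material
16 | methyl 3-{3-[(3S)-4-(benzyloxy)-3-methylbutyl]-4-methoxyphenyl}prop-2-ynoate | COC(=O)C#Cc1ccc(OC)c(CC[C@H](C)COCc2ccccc2)c1 | intermediate
17 | methyl (Z)-3-[3-(benzyloxy)-2-bromo-4,5-dimethoxyphenoxy]-3-{3-[(3S)-4-(benzyloxy)-3-methylbutyl]-4-methoxyphenyl}prop-2-enoate | COC(=O)/C=C(\Oc1cc(OC)c(OC)c(OCc2ccccc2)c1Br)c1ccc(OC)c(CC[C@H](C)COCc2ccccc2)c1 | intermediate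
18 | (Z)-3-[3-(benzyloxy)-2-bromo-4,5-dimethoxyphenoxy]-3-{3-[(3S)-4-(benzyloxy)-3-methylbutyl]-4-methoxyphenyl}prop-2-enoic acid | OC(=O)/C=C(\Oc1cc(OC)c(OC)c(OCc2ccccc2)c1Br)c1ccc(OC)c(CC[C@H](C)COCc2ccccc2)c1 | intermediate
19 | mixed anhydride of acid 18 with trifluoroacetic acid | FC(F)(F)C(=O)OC(=O)/C=C(\Oc1cc(OC)c(OC)c(OCc2ccccc2)c1Br)c1ccc(OC)c(CC[C@H](C)COCc2ccccc2)c1 | intermediate (not isolated)
20 | 7-(benzyloxy)-2-{3-[(3S)-4-(benzyloxy)-3-methylbutyl]-4-methoxyphenyl}-8-bromo-5,6-dimethoxy-4H-chromen-4-one | COc1ccc(-c2cc(=O)c3c(OC)c(OC)c(OCc4ccccc4)c(Br)c3o2)cc1CC[C@H](C)COCc1ccccc1 | intermediate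
21 | 3-lithio derivative of flavone 20 | COc1ccc(-c2oc3c(Br)c(OCc4ccccc4)c(OC)c(OC)c3c(=O)c2[Li])cc1CC[C@H](C)COCc1ccccc1 | intermediate (not isolated)
22 | dimethyl boronate at C3 of flavone 20 | COB(OC)c1c(-c2ccc(OC)c(CC[C@H](C)COCc3ccccc3)c2)oc2c(Br)c(OCc3ccccc3)c(OC)c(OC)c2c1=O | intermediate (not isolated)
23 | 7-(benzyloxy)-2-{3-[(3S)-4-(benzyloxy)-3-methylbutyl]-4-methoxyphenyl}-8-bromo-3-hydroxy-5,6-dimethoxy-4H-chromen-4-one | COc1ccc(-c2oc3c(Br)c(OCc4ccccc4)c(OC)c(OC)c3c(=O)c2O)cc1CC[C@H](C)COCc1ccccc1 | intermediate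
24 | 3,7-dihydroxy-2-{3-[(3S)-4-hydroxy-3-methylbutyl]-4-methoxyphenyl}-5,6-dimethoxy-4H-chromen-4-one | COc1ccc(-c2oc3cc(O)c(OC)c(OC)c3c(=O)c2O)cc1CC[C@H](C)CO | target

Total step count: 14 steps.
Longest linear sequence: 11 steps (steps 4 to 14, from methyl (R)-3-hydroxy-2-methylpropanoate 6).

Steps most likely to fail

1. Step 12. The vinylogous acyl donor may be too weakly electrophilic to acylate ring A before the acid starts to cleave the benzyl ethers, or the E isomer may equilibrate too slowly. The fallback forms the same C4–C4a bond by palladium-catalysed carbonylative annulation, which needs no acid. It sets out from phenol 5 and iodide 14 and comes back to the route at flavone 20. Phenol 5 would be iodinated at its only free ring position (NIS, MeCN, rt) to give 3-(benzyloxy)-2-bromo-6-iodo-4,5-dimethoxyphenol F1. Iodide 14 would be coupled with trimethylsilylacetylene (PdCl2(PPh3)2, CuI, Et3N, rt) to ({3-[(3S)-4-(benzyloxy)-3-methylbutyl]-4-methoxyphenyl}ethynyl)trimethylsilane F2 and desilylated (K2CO3, MeOH) to 2-[(3S)-4-(benzyloxy)-3-methylbutyl]-4-ethynyl-1-methoxybenzene F3. F1, F3 and CO (1 atm) with PdCl2(PPh3)2 in Et2NH should undergo carbonylative Sonogashira coupling at the C–I bond, leaving the hindered C–Br bond alone. The resulting 1-[4-(benzyloxy)-3-bromo-2-hydroxy-5,6-dimethoxyphenyl]-3-{3-[(3S)-4-(benzyloxy)-3-methylbutyl]-4-methoxyphenyl}prop-2-yn-1-one F4 would close in the flask by 6-endo addition of the phenol to give 20.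

2. Step 10. The conjugate addition may be slow, because the p-methoxyphenyl group lowers the electrophilicity of the ynoate and the phenoxide is flanked by bromine, and the ester may be cleaved at the temperatures then needed. The fallback makes the C–O bond first on the unsubstituted propiolate and the C–aryl bond second. It sets out from phenol 5, methyl propiolate 15 and iodide 14 and comes back at ester 17. Phenol 5 and 15 with DABCO (cat.) in CH2Cl2 at rt should give methyl (E)-3-[3-(benzyloxy)-2-bromo-4,5-dimethoxyphenoxy]prop-2-enoate F5. Heck arylation of F5 with 14 (Pd(OAc)2, n-Bu4NCl, NaHCO3, DMF, 80 °C) should place the aryl group on the oxygen-bearing β-carbon; syn addition and syn β-hydride elimination leave the aryloxy group cis to the ester, which is 17.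

3. Step 13. Metalation at C3 may be incomplete or accompanied by attack of the base on the pyranone, and the electron-rich flavonol may be over-oxidised in the peroxide stage. The fallback is electrophilic oxygenation in place of deprotonation. It sets out from flavone 20 and comes back at flavonol 23. Dimethyldioxirane in acetone (0 °C → rt) should epoxidise the C2=C3 bond to give the 2,3-epoxide of flavone 20 (both epoxide diastereomers) F6, and p-TsOH (cat.) in CH2Cl2 should open it through the C2 oxocarbenium ion, with loss of the C3 proton, to give 23.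

Further compounds
F1 | step 12 | 3-(benzyloxy)-2-bromo-6-iodo-4,5-dimethoxyphenol | COc1c(I)c(O)c(Br)c(OCc2ccccc2)c1OC
F2 | step 12 | ({3-[(3S)-4-(benzyloxy)-3-methylbutyl]-4-methoxyphenyl}ethynyl)trimethylsilane | COc1ccc(C#C[Si](C)(C)C)cc1CC[C@H](C)COCc1ccccc1
F3 | step 12 | 2-[(3S)-4-(benzyloxy)-3-methylbutyl]-4-ethynyl-1-methoxybenzene | COc1ccc(C#C)cc1CC[C@H](C)COCc1ccccc1
F4 | step 12 | 1-[4-(benzyloxy)-3-bromo-2-hydroxy-5,6-dimethoxyphenyl]-3-{3-[(3S)-4-(benzyloxy)-3-methylbutyl]-4-methoxyphenyl}prop-2-yn-1-one | COc1ccc(C#CC(=O)c2c(O)c(Br)c(OCc3ccccc3)c(OC)c2OC)cc1CC[C@H](C)COCc1ccccc1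
F5 | step 10 | methyl (E)-3-[3-(benzyloxy)-2-bromo-4,5-dimethoxyphenoxy]prop-2-enoate | COC(=O)/C=C/Oc1cc(OC)c(OC)c(OCc2ccccc2)c1Br
F6 | step 13 | 2,3-epoxide of flavone 20 (2,3-epoxyflavanone, both epoxide diastereomers) | COc1ccc(C23OC2C(=O)c2c(OC)c(OC)c(OCc4ccccc4)c(Br)c2O3)cc1CC[C@H](C)COCc1ccccc1
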